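The easy step is to add the readings up, and the meeting began there.

- maple: D 0.020 M; the very flask that is asked about, followed so far
- flask: D 0.020 M; time 6.0 h

maple run (percent of the D charged)

| time / min | G / % | Q / % |
|---|---|---|
| 20.0 | 7 | 22 |
| 40.0 | 9 | 28 |
| 50.0 | 9 | 38 |
| 80.0 | 11 | 42 |

(scatter of a reading: 2 percentage points)

- the analysis behind the earlier runs scatters by 2 percentage points, standard deviation
- a reading or a percentage of Q counts all its forms, free or not

* share of G in G plus Q at 1.0 min
* share of G in G plus Q at 6.0 h

The first member noted that the maple run is the early part of the very flask asked about, so its readings speak directly to the question. She proposed treating G as a small correction to Q. Summing each column before dividing lets the scatter of 2 percentage points per reading partly cancel, whereas four separate ratios each carry it in full. Her carried quantity was the pooled share s = ΣG/(ΣG + ΣQ), the selectivity between the two products, which these scattered readings put at 21.7%.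

The second member, who made the forecast, read the flask as “two parallel routes from D with a fixed ratio”. He therefore entered 22% at 1.0 min and 22% at 6.0 h, while granting that both times lie outside the readings.

The flask gave 17.5% at 1.0 min and 17.4% at 6.0 h, both within the forecast's margin, the later one 4.3 points below s.

    D ⇌ Q (K = 0.720, k = 1.00 h⁻¹)
    D ⇌ G (K = 2.80, k = 0.210 h⁻¹)
    X ⇌ Q, rate k3*(cs3 - [Q]) while solid is left; crystals form when [Q] > cs3 (solubility = 0.230 mM, k = 5.50 h⁻¹)
    D ⇌ L (K = 29.0, k = 0.730 h⁻¹)

In this flask the share is held down because so little Q dissolves: with that low solubility taken away, the share at 6.0 h is 78.5% instead of 17.4%. At 6.00 h this flask holds 44.6% of the D charged as the solid form X, within the 45.7% counted as Q. The neighbour flask, charged with 0.0050 M of D, holds 28.8% of its charge as X within 33.1% of Q at that time, and its share of 26.2% stands 4.5 points above s.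

The runs were computed with constants of no real substance.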